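**Assumption:** the target has no stereocentre (it is achiral), so no stereocontrol is needed; reagents that only deliver atoms (MOMCl, Me2SO4, Eschenmoser's salt) are named with SMILES but not numbered.

**Retrosynthetic overview**
1. Cut the ArCH2–Ar' bond next to the trihydroxy ring: an ortho-quinone methide of the dimethoxy ring (from its phenolic Mannich base) plus isobutyryl-methylphloroglucinol 3.
2. The dimethoxy phenol 6 comes from the same 3 by 4-O-MOM protection, 2,6-di-O-methylation and MOM removal.
3. 3 comes from 2-methylphloroglucinol and isobutyryl chloride by Friedel–Crafts acylation.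
4. No ring is formed: both benzene rings are bought intact as 2-methylphloroglucinol. The trihydroxy ring is finished first (step 1), the dimethoxy ring is elaborated from it (steps 2–5), and the two are joined last (step 6).

**Route**

Step 1
Reactants: 1 2-methylbenzene-1,3,5-triol (2-methylphloroglucinol); 2 2-methylpropanoyl chloride (isobutyryl chloride)
Product: 3 1-(2,4,6-trihydroxy-3-methylphenyl)-2-methylpropan-1-one
Conditions: AlCl3 (3.5 equiv), PhNO2–CH2Cl2, 0 °C to rt then 50 °C; ice/aq. HCl work-up
Reagents that add atoms: none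
Why: Friedel–Crafts C-acylation of the very electron-rich phloroglucinol nucleus, whose two free ring carbons are equivalent, and the first acyl group deactivates the ring against a second acylation.

Step 2
Reactants: 3 1-(2,4,6-trihydroxy-3-methylphenyl)-2-methylpropan-1-one
Product: 4 1-[2,6-dihydroxy-4-(methoxymethoxy)-3-methylphenyl]-2-methylpropan-1-one
Conditions: MOMCl (1.05 equiv), i-Pr2NEt (1.2 equiv), CH2Cl2, 0 °C
Reagents that add atoms: chloromethyl methyl ether (MOMCl), COCCl
Why: Williamson-type O-alkylation (MOM ether formation) in which the 4-OH para to the ketone is the most acidic and least hindered hydroxyl, while the 2- and 6-OH are hydrogen-bonded to or crowded by the acyl group, so one equivalent of MOMCl reacts at O-4.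

Step 3
Reactants: 4 1-[2,6-dihydroxy-4-(methoxymethoxy)-3-methylphenyl]-2-methylpropan-1-one
Product: 5 1-[2,6-dimethoxy-4-(methoxymethoxy)-3-methylphenyl]-2-methylpropan-1-one
Conditions: Me2SO4 (4 equiv), K2CO3 (6 equiv), acetone, reflux, 24 h
Reagents that add atoms: dimethyl sulfate, COS(=O)(=O)OC
Why: Williamson O-methylation under forcing conditions etherifies both chelated ortho-hydroxyls, K2CO3/acetone favours O- over C-methylation, and the MOM acetal is stable to base.

Step 4
Reactants: 5 1-[2,6-dimethoxy-4-(methoxymethoxy)-3-methylphenyl]-2-methylpropan-1-one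
Product: 6 1-(4-hydroxy-2,6-dimethoxy-3-methylphenyl)-2-methylpropan-1-one
Conditions: conc. HCl (cat.), MeOH, 50 °C
Reagents that add atoms: none
Why: Acid-catalysed acetal cleavage (transacetalisation of the MOM group to dimethoxymethane) frees the 4-OH, while aryl methyl ethers and the hindered ketone are inert to dilute methanolic HCl.

Step 5
Reactants: 6 1-(4-hydroxy-2,6-dimethoxy-3-methylphenyl)-2-methylpropan-1-one
Product: 7 1-[3-[(dimethylamino)methyl]-4-hydroxy-2,6-dimethoxy-5-methylphenyl]-2-methylpropan-1-one
Conditions: CH2=NMe2+ I− (1.3 equiv), Et3N (1.5 equiv), CH2Cl2, rt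
Reagents that add atoms: N,N-dimethylmethyleneiminium iodide (Eschenmoser's salt), C=[N+](C)C.[I-]
Why: Mannich reaction (electrophilic aromatic aminomethylation) at the only free ring carbon, which is ortho to the phenol and ortho/para to the two methoxy groups.

Step 6
Reactants: 7 1-[3-[(dimethylamino)methyl]-4-hydroxy-2,6-dimethoxy-5-methylphenyl]-2-methylpropan-1-one; 3 1-(2,4,6-trihydroxy-3-methylphenyl)-2-methylpropan-1-one
Product: 9 1-[3-[[2-hydroxy-4,6-dimethoxy-3-methyl-5-(2-methylpropanoyl)phenyl]methyl]-2,4,6-trihydroxy-5-methylphenyl]-2-methylpropan-1-one (target), via ortho-quinone methide 8 (not isolated)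
Conditions: 3 (1.5 equiv), 1,4-dioxane, 100 °C, N2 stream
Reagents that add atoms: none
Why: Thermal elimination of Me2NH from the phenolic Mannich base (assisted by the acidic phloroglucinol) gives ortho-quinone methide 8, which is trapped by Michael-type C-alkylation at the single free nuclear carbon of 3 and rearomatises to the diarylmethane; no stereocentre is created.

**Compound list**
1 | 2-methylbenzene-1,3,5-triol (2-methylphloroglucinol) | Cc1c(O)cc(O)cc1O | starting material
2 | 2-methylpropanoyl chloride (isobutyryl chloride) | CC(C)C(=O)Cl | starting material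
3 | 1-(2,4,6-trihydroxy-3-methylphenyl)-2-methylpropan-1-one | CC(C)C(=O)c1c(O)cc(O)c(C)c1O | intermediate
4 | 1-[2,6-dihydroxy-4-(methoxymethoxy)-3-methylphenyl]-2-methylpropan-1-one | CC(C)C(=O)c1c(O)cc(OCOC)c(C)c1O | intermediate
5 | 1-[2,6-dimethoxy-4-(methoxymethoxy)-3-methylphenyl]-2-methylpropan-1-one | CC(C)C(=O)c1c(OC)cc(OCOC)c(C)c1OC | intermediate
6 | 1-(4-hydroxy-2,6-dimethoxy-3-methylphenyl)-2-methylpropan-1-one | CC(C)C(=O)c1c(OC)cc(O)c(C)c1OC | intermediate
7 | 1-[3-[(dimethylamino)methyl]-4-hydroxy-2,6-dimethoxy-5-methylphenyl]-2-methylpropan-1-one | CC(C)C(=O)c1c(OC)c(CN(C)C)c(O)c(C)c1OC | intermediate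
8 | 3,5-dimethoxy-2-methyl-6-methylidene-4-(2-methylpropanoyl)cyclohexa-2,4-dien-1-one (ortho-quinone methide, not isolated) | CC(C)C(=O)C1=C(OC)C(=C)C(=O)C(C)=C1OC | intermediate
9 | 1-[3-[[2-hydroxy-4,6-dimethoxy-3-methyl-5-(2-methylpropanoyl)phenyl]methyl]-2,4,6-trihydroxy-5-methylphenyl]-2-methylpropan-1-one | COc1c(C)c(O)c(Cc2c(O)c(C)c(O)c(C(=O)C(C)C)c2O)c(OC)c1C(=O)C(C)C | target

**Totals**
Total step count: 6. Longest linear sequence: 6 steps (1 → 3 → 4 → 5 → 6 → 7 → 9); compound 3 is used again as the coupling partner in step 6.

**Three steps most likely to fail, with fallbacks**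

Risk at step 2 (mono-MOM protection may give 4-mono/2,4-bis mixtures). The fallback reverses the order to "methylate first, acylate second" and uses no protecting group. It sets out from 1, which is heated in methanol saturated with dry HCl (Fischer-type partial etherification, as for phloroglucinol to 3,5-dimethoxyphenol) to give 3,5-dimethoxy-2-methylphenol F1; the unhindered OH para to the methyl and one flanking OH are etherified. Friedel–Crafts acylation of F1 with 2 (AlCl3, CH2Cl2–PhNO2, 0 °C) puts the acyl group between the two methoxy groups and gives 6. The chelated ortho-acyl isomer 1-(2-hydroxy-4,6-dimethoxy-3-methylphenyl)-2-methylpropan-1-one F2 forms alongside and is removed by extracting 6 into cold dilute alkali or by chromatography. The route is rejoined at 6.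

Risk at step 5 (the Mannich reaction may stall on the crowded, acyl-bearing phenol or revert). The fallback replaces the amine leaving group by a hydroxyl. It sets out from 6, which is ortho-formylated (MgCl2, Et3N, paraformaldehyde, MeCN, reflux) to 2-hydroxy-4,6-dimethoxy-3-methyl-5-(2-methylpropanoyl)benzaldehyde F3. NaBH4 in MeOH at 0 °C reduces only the aldehyde (the di-ortho-substituted ketone is too hindered) to 1-[4-hydroxy-3-(hydroxymethyl)-2,6-dimethoxy-5-methylphenyl]-2-methylpropan-1-one F4. Warming F4 with 3 and catalytic TsOH in dioxane loses water to give the same ortho-quinone methide, so the route is rejoined at 8 and continues to 9 as in step 6.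

Risk at step 6 (the quinone methide may form sluggishly or dimerise before 3 captures it). The fallback reverses the polarity of the coupling. It sets out from 3, which is aminomethylated with one equivalent of Eschenmoser's salt (MeCN, 0 °C) to 1-[3-[(dimethylamino)methyl]-2,4,6-trihydroxy-5-methylphenyl]-2-methylpropan-1-one F5. This phloroglucinol Mannich base loses dimethylamine much more readily, on gentle warming in dioxane with NaOAc, to give 3,5-dihydroxy-4-methyl-6-methylidene-2-(2-methylpropanoyl)cyclohexa-2,4-dien-1-one F6. An excess of phenol 6 captures F6 at its only free ring carbon, and the route is rejoined at 9.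

**Further compounds**
F1 | step 2 | 3,5-dimethoxy-2-methylphenol | COc1cc(OC)c(C)c(O)c1
F2 | step 2 | 1-(2-hydroxy-4,6-dimethoxy-3-methylphenyl)-2-methylpropan-1-one | CC(C)C(=O)c1c(O)c(C)c(OC)cc1OC
F3 | step 5 | 2-hydroxy-4,6-dimethoxy-3-methyl-5-(2-methylpropanoyl)benzaldehyde | CC(C)C(=O)c1c(OC)c(C=O)c(O)c(C)c1OC
F4 | step 5 | 1-[4-hydroxy-3-(hydroxymethyl)-2,6-dimethoxy-5-methylphenyl]-2-methylpropan-1-one | CC(C)C(=O)c1c(OC)c(CO)c(O)c(C)c1OC
F5 | step 6 | 1-[3-[(dimethylamino)methyl]-2,4,6-trihydroxy-5-methylphenyl]-2-methylpropan-1-one | CC(C)C(=O)c1c(O)c(C)c(O)c(CN(C)C)c1O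
F6 | step 6 | 3,5-dihydroxy-4-methyl-6-methylidene-2-(2-methylpropanoyl)cyclohexa-2,4-dien-1-one | CC(C)C(=O)C1=C(O)C(C)=C(O)C(=C)C1=O
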